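**Plan**

- Rings: A = trimethylcyclohexane, B = cyclohexene, C = cyclopentane, D = oxetanone. Cuts: (a) rings C and D together, through the C–C bond between the lactone α-carbon and the O–CH carbon and through the acyl C–O bond, giving ring-B aldehyde acid 22; (b) the sp2–CH2 bond of the propanoic arm (enol triflate + alkylzinc; the triflate comes from a 2-substituted cyclohexenone); (c) two σ bonds of ring B by Diels–Alder, giving diene 6 and E-enoyl imide 12; (d) the bond from the ring-A quaternary carbon to the alkene carbon (conjugate addition to 3-methylcyclohexenone).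
- Forward order: ring-A quaternary carbon (step 1), gem-dimethyl group and diene (2–4), ring B (7), butanoate, allylic oxygenation, regiospecific enol triflate and arm (8–13), unmasking (14, 15), rings C and D last (16).
- Feature used: the oxetanone is fused to ring C across its α-carbon and its O–CH carbon. The chain O=CH–C(sp3, ring B)–C(sp2, ring B)–CH2–CH2–CO2H therefore holds formyl and acid carbons 1,6: one aldol bond closes ring C, and the cis alkoxide is held against the activated acyl group to close ring D.
- Stereochemistry: ring-A quaternary carbon (R) from the chiral N-heterocyclic carbene ligand used with Cu(OTf)2; the two ring-B CH centres (trans) from the E dienophile and the (R)-oxazolidinone; the two lactone carbons from the ring-fusion centre during the bis-cyclisation.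

Key step: step 16

Assumption: in step 1 the enantiomer of the chiral carbene precursor is the one that delivers the (R)-ketone 3; descriptors are read from the target SMILES (ring-A quaternary carbon R, CH–CH2O carbon R, ring-fusion CH S, lactone α-carbon S, O–CH carbon R).

Step 1
Reactants: 1 3-methylcyclohex-2-en-1-one
Product: 3 (3R)-3-methyl-3-[1-(trimethylsilyl)ethenyl]cyclohexan-1-one, via diisobutylaluminium enolate 2 (not isolated)
Conditions: i-Bu2AlH, HC≡CSiMe3, hexanes/THF, 55 °C; then 1, Cu(OTf)2 (5 mol%), chiral sulfonate-bearing N-heterocyclic carbene ligand (from its imidazolinium salt, 5 mol%), THF, −78 to −15 °C; aq. work-up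
Reagents that add atoms: diisobutyl[1-(trimethylsilyl)ethenyl]aluminium C=C([Si](C)(C)C)[Al](CC(C)C)CC(C)C, made in the flask from ethynyltrimethylsilane C#C[Si](C)(C)C
Why: Enantioselective conjugate addition of a silyl-substituted vinylalane to a β-methyl cyclohexenone, catalysed by Cu(OTf)2 and a chiral N-heterocyclic carbene, is an established route to vinyl-bearing quaternary centres, the carbene bound to copper delivering the alkenyl group to one enone face so that the ring-A quaternary carbon forms as R, while the silyl group fixes the regiochemistry of the alane and is the handle for step 3.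

Step 2
Reactants: 3 (3R)-3-methyl-3-[1-(trimethylsilyl)ethenyl]cyclohexan-1-one
Product: 4 trimethyl{1-[(1R)-1,3,3-trimethylcyclohexyl]ethenyl}silane
Conditions: Me2Zn, TiCl4 (gives Me2TiCl2, 2.5 equiv), CH2Cl2, −40 to 0 °C
Reagents that add atoms: dichlorodimethyltitanium C[Ti](C)(Cl)Cl, made in the flask from dimethylzinc C[Zn]C
Why: Titanium-mediated geminal dimethylation of a ketone (methyl addition, ionisation of the tertiary titanium alkoxide, second methyl transfer) turns C=O directly into CMe2, the tertiary cation being one carbon away from the quaternary centre so that no 1,2-shift or loss of configuration is expected and the α-silyl vinyl group being a poor cation trap.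

Step 3
Reactants: 4 trimethyl{1-[(1R)-1,3,3-trimethylcyclohexyl]ethenyl}silane
Product: 5 (1R)-1-(1-iodoethenyl)-1,3,3-trimethylcyclohexane
Conditions: N-iodosuccinimide, (CF3)2CHOH, 0 °C
Reagents that add atoms: N-iodosuccinimide O=C1CCC(=O)N1I
Why: Electrophilic ipso-iododesilylation of the vinylsilane replaces silicon by iodine at the same carbon through a β-silyl-stabilised cation in the ionising fluoroalcohol, giving the 1-iodoethenyl group without touching the stereocentre.

Step 4
Reactants: 5 (1R)-1-(1-iodoethenyl)-1,3,3-trimethylcyclohexane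
Product: 6 (1R)-1-(buta-1,3-dien-2-yl)-1,3,3-trimethylcyclohexane
Conditions: CH2=CHSnBu3, Pd(PPh3)4 (5 mol%), CuI (10 mol%), DMF, 50 °C
Reagents that add atoms: tributyl(vinyl)stannane C=C[Sn](CCCC)(CCCC)CCCC
Why: Stille coupling of the alkenyl iodide with the vinylstannane (CuI accelerating transmetalation at the hindered site) joins two sp2 carbons and gives the 2-substituted butadiene, no stereocentre being involved.

Step 5
Reactants: 7 allyl benzyl ether; 8 acrylic acid
Product: 9 (2E)-4-(benzyloxy)but-2-enoic acid
Conditions: second-generation Grubbs catalyst RuCl2(=CHPh)(PCy3)(1,3-dimesitylimidazolidin-2-ylidene) (3 mol%), CH2Cl2, 40 °C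
Reagents that add atoms: none
Why: Olefin cross-metathesis between an allyl ether and acrylic acid, an electron-poor partner that does not homodimerise, should give the E-enoic acid under thermodynamic control with loss of ethene.

Step 6
Reactants: 9 (2E)-4-(benzyloxy)but-2-enoic acid; 10 (4R)-4-benzyl-1,3-oxazolidin-2-one
Product: 12 (4R)-4-benzyl-3-[(2E)-4-(benzyloxy)but-2-enoyl]-1,3-oxazolidin-2-one, via mixed pivalic anhydride 11 (not isolated)
Conditions: t-BuCOCl, Et3N, THF, −20 °C; then 10, LiCl, −20 °C to rt
Reagents that add atoms: none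
Why: N-Acylation of the oxazolidinone by the mixed pivalic anhydride under LiCl/Et3N activation is the standard mild entry to enoyl imides and avoids conjugate addition to the acceptor, the auxiliary stereocentre being untouched.

Step 7
Reactants: 6 (1R)-1-(buta-1,3-dien-2-yl)-1,3,3-trimethylcyclohexane; 12 (4R)-4-benzyl-3-[(2E)-4-(benzyloxy)but-2-enoyl]-1,3-oxazolidin-2-one
Product: 13 (4R)-4-benzyl-3-{[(1R,6R)-6-[(benzyloxy)methyl]-4-[(1R)-1,3,3-trimethylcyclohexyl]cyclohex-3-en-1-yl]carbonyl}-1,3-oxazolidin-2-one
Conditions: Et2AlCl (1.4 equiv per imide), CH2Cl2, −78 to −30 °C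
Reagents that add atoms: none
Why: Oxazolidinone-auxiliary Diels–Alder reaction of the aluminium-chelated s-cis enoyl imide with a 2-substituted butadiene, in which the imide-bearing carbon ends para to the ring-A substituent, the E geometry of the dienophile becomes the trans relation of the two new ring-B centres, and the benzyl group of the (R)-auxiliary blocks one alkene face so that the diene adds to the other to give (1R,6R).

Step 8
Reactants: 13 (4R)-4-benzyl-3-{[(1R,6R)-6-[(benzyloxy)methyl]-4-[(1R)-1,3,3-trimethylcyclohexyl]cyclohex-3-en-1-yl]carbonyl}-1,3-oxazolidin-2-one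
Product: 14 {(1R,6R)-6-[(benzyloxy)methyl]-4-[(1R)-1,3,3-trimethylcyclohexyl]cyclohex-3-en-1-yl}methanol
Conditions: LiBH4, MeOH (1 equiv), Et2O, 0 °C
Reagents that add atoms: none
Why: Reductive cleavage of the N-acyl oxazolidinone with LiBH4 (hydride attack at the exocyclic imide carbonyl, then reduction of the released aldehyde) gives the primary alcohol and returns the auxiliary without deprotonating either stereocentre.

Step 9
Reactants: 14 {(1R,6R)-6-[(benzyloxy)methyl]-4-[(1R)-1,3,3-trimethylcyclohexyl]cyclohex-3-en-1-yl}methanol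
Product: 15 {(1R,6R)-6-[(benzyloxy)methyl]-4-[(1R)-1,3,3-trimethylcyclohexyl]cyclohex-3-en-1-yl}methyl butanoate
Conditions: n-PrCOCl, pyridine, DMAP (cat.), CH2Cl2, 0 °C to rt
Reagents that add atoms: butanoyl chloride CCCC(=O)Cl
Why: Acylation of the unhindered primary alcohol under pyridine/DMAP catalysis installs the ester of the target at once, the benzyl ether keeping the second hydroxymethyl carbon distinct.

Step 10
Reactants: 15 {(1R,6R)-6-[(benzyloxy)methyl]-4-[(1R)-1,3,3-trimethylcyclohexyl]cyclohex-3-en-1-yl}methyl butanoate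
Product: 16 {(1R,6R)-6-[(benzyloxy)methyl]-5-hydroxy-4-[(1R)-1,3,3-trimethylcyclohexyl]cyclohex-3-en-1-yl}methyl butanoate (carbinol epimers)
Conditions: SeO2 (0.5 equiv), t-BuOOH (3 equiv), CH2Cl2, rt
Reagents that add atoms: selenium dioxide O=[Se]=O; tert-butyl hydroperoxide CC(C)(C)OO
Why: Selenium dioxide allylic oxidation (Riley oxidation: ene reaction at the less substituted alkene carbon, then [2,3]-sigmatropic shift) hydroxylates the allylic position on the more substituted alkene carbon, here the single ring CH2 between the ring-A-bearing carbon and the CH(CH2OBn) carbon, and returns the double bond to its place, the new carbinol configuration being irrelevant because it is oxidised in step 11 and any enone from over-oxidation being the next product already.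

Step 11
Reactants: 16 {(1R,6R)-6-[(benzyloxy)methyl]-5-hydroxy-4-[(1R)-1,3,3-trimethylcyclohexyl]cyclohex-3-en-1-yl}methyl butanoate (carbinol epimers)
Product: 17 {(1R,6R)-6-[(benzyloxy)methyl]-5-oxo-4-[(1R)-1,3,3-trimethylcyclohexyl]cyclohex-3-en-1-yl}methyl butanoate
Conditions: Dess–Martin periodinane, CH2Cl2, rt
Reagents that add atoms: none
Why: Dess–Martin oxidation of the secondary allylic alcohol gives the 2-substituted cyclohexenone under neutral conditions, so the α′ stereocentre with its β-benzyloxy group should be neither epimerised nor eliminated.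

Step 12
Reactants: 17 {(1R,6R)-6-[(benzyloxy)methyl]-5-oxo-4-[(1R)-1,3,3-trimethylcyclohexyl]cyclohex-3-en-1-yl}methyl butanoate
Product: 19 (5R,6R)-6-[(benzyloxy)methyl]-5-[(butanoyloxy)methyl]-2-[(1R)-1,3,3-trimethylcyclohexyl]cyclohex-1-en-1-yl trifluoromethanesulfonate, via lithium enolate 18 (not isolated)
Conditions: LiBH(s-Bu)3, THF, −78 °C; then PhNTf2, −78 to 0 °C
Reagents that add atoms: N-phenylbis(trifluoromethanesulfonimide) O=S(=O)(N(c1ccccc1)S(=O)(=O)C(F)(F)F)C(F)(F)F
Why: Conjugate reduction with enolate trapping, in which the bulky borohydride adds 1,4 (1,2-attack is blocked by the α-tert-alkyl group) to give the tetrasubstituted lithium enolate regiospecifically and O-sulfonylation fixes the double bond between the former carbonyl carbon and the ring-A-bearing carbon, no stereocentre being formed.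

Step 13
Reactants: 19 (5R,6R)-6-[(benzyloxy)methyl]-5-[(butanoyloxy)methyl]-2-[(1R)-1,3,3-trimethylcyclohexyl]cyclohex-1-en-1-yl trifluoromethanesulfonate
Product: 20 benzyl 3-{(5R,6S)-6-[(benzyloxy)methyl]-5-[(butanoyloxy)methyl]-2-[(1R)-1,3,3-trimethylcyclohexyl]cyclohex-1-en-1-yl}propanoate
Conditions: BrZnCH2CH2CO2Bn (from BrCH2CH2CO2Bn, Zn, LiCl, THF), Pd(OAc)2 (5 mol%), SPhos (10 mol%), THF/NMP, 50 °C
Reagents that add atoms: [3-(benzyloxy)-3-oxopropyl]zinc bromide Br[Zn]CCC(=O)OCc1ccccc1, made in the flask from benzyl 3-bromopropanoate BrCCC(=O)OCc1ccccc1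
Why: Negishi coupling of the enol triflate with a functionalised primary alkylzinc bromide (bulky electron-rich biarylphosphine to favour reductive elimination over β-hydride elimination) attaches the three-carbon ester arm and completes the tetrasubstituted alkene, esters and ethers being tolerated by the organozinc.

Step 14
Reactants: 20 benzyl 3-{(5R,6S)-6-[(benzyloxy)methyl]-5-[(butanoyloxy)methyl]-2-[(1R)-1,3,3-trimethylcyclohexyl]cyclohex-1-en-1-yl}propanoate
Product: 21 3-{(5R,6S)-5-[(butanoyloxy)methyl]-6-(hydroxymethyl)-2-[(1R)-1,3,3-trimethylcyclohexyl]cyclohex-1-en-1-yl}propanoic acid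
Conditions: H2 (1 atm), Pd/C (10%), EtOAc, rt
Reagents that add atoms: none
Why: Hydrogenolysis over palladium on carbon cleaves the benzyl ether and the benzyl ester in one operation, while the tetrasubstituted alkene flanked by a quaternary carbon should be too hindered to be reduced at one atmosphere.

Step 15
Reactants: 21 3-{(5R,6S)-5-[(butanoyloxy)methyl]-6-(hydroxymethyl)-2-[(1R)-1,3,3-trimethylcyclohexyl]cyclohex-1-en-1-yl}propanoic acid
Product: 22 3-{(5R,6S)-5-[(butanoyloxy)methyl]-6-formyl-2-[(1R)-1,3,3-trimethylcyclohexyl]cyclohex-1-en-1-yl}propanoic acid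
Conditions: Dess–Martin periodinane, CH2Cl2, 0 °C to rt
Reagents that add atoms: none
Why: Dess–Martin oxidation converts the primary alcohol into the aldehyde without base, so the α-stereocentre of the β,γ-unsaturated aldehyde should not epimerise and the alkene should not move into conjugation, the crude aldehyde acid being used at once.

Step 16
Reactants: 22 3-{(5R,6S)-5-[(butanoyloxy)methyl]-6-formyl-2-[(1R)-1,3,3-trimethylcyclohexyl]cyclohex-1-en-1-yl}propanoic acid
Product: 25 target β-lactone CNP0144861.2, via acylpyridinium iodide 23 (not isolated), via cis-aldolate zwitterion 24 (not isolated)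
Conditions: 2-chloro-1-methylpyridinium iodide (3 equiv), 4-pyrrolidinopyridine (1 equiv), i-Pr2NEt (4 equiv), MeCN, 23 °C, slow addition of 22
Reagents that add atoms: none
Why: The carboxylate displaces chloride from the pyridinium salt, 4-pyrrolidinopyridine takes over the acyl group to give acylpyridinium 23, and i-Pr2NEt removes an α-proton to give an ammonium enolate that adds to the formyl group (aldolate 24), whose alkoxide then expels the pyridine and closes the oxetanone. The closest known reaction type is the nucleophile-promoted aldol-lactonisation (NCAL) of aldehyde acids to cyclopentane-fused β-lactones. Ring C closes by a 5-(enolexo)-exo-trig aldol addition and ring D by a 4-exo-trig acyl substitution. The lactone α-carbon (S) and the O–CH carbon (R) come out cis because only the cis aldolate can reach the acyl carbon, the aldol step being reversible for the other isomer; the sense at the O–CH carbon is dictated by the resident ring-B centres, the formyl oxygen and the acylpyridinium arm taking the face of the forming five-membered ring that carries the ring-fusion hydrogen, anti to the ring-B carbon bearing the butanoyloxymethyl group. The step needs the aldol event to be faster than epimerisation of the α-branched β,γ-unsaturated aldehyde or migration of the double bond into conjugation, which the five-membered intramolecular transition state, the hindered tertiary α-C–H and slow addition of 22 into excess activating agent should secure; the ester and the tetrasubstituted alkene are spectators.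

**Compound list**

1 | 3-methylcyclohex-2-en-1-one | CC1=CC(=O)CCC1 | starting material
2 | diisobutylaluminium (3R)-3-methyl-3-[1-(trimethylsilyl)ethenyl]cyclohex-1-en-1-olate | C=C([Si](C)(C)C)[C@]1(C)CCCC(O[Al](CC(C)C)CC(C)C)=C1 | intermediate
3 | (3R)-3-methyl-3-[1-(trimethylsilyl)ethenyl]cyclohexan-1-one | C=C([Si](C)(C)C)[C@]1(C)CCCC(=O)C1 | intermediate
4 | trimethyl{1-[(1R)-1,3,3-trimethylcyclohexyl]ethenyl}silane | C=C([Si](C)(C)C)[C@]1(C)CCCC(C)(C)C1 | intermediate
5 | (1R)-1-(1-iodoethenyl)-1,3,3-trimethylcyclohexane | C=C(I)[C@]1(C)CCCC(C)(C)C1 | intermediate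
6 | (1R)-1-(buta-1,3-dien-2-yl)-1,3,3-trimethylcyclohexane | C=CC(=C)[C@]1(C)CCCC(C)(C)C1 | intermediate
7 | allyl benzyl ether | C=CCOCc1ccccc1 | starting material
8 | acrylic acid | C=CC(=O)O | starting material
9 | (2E)-4-(benzyloxy)but-2-enoic acid | OC(=O)/C=C/COCc1ccccc1 | intermediate
10 | (4R)-4-benzyl-1,3-oxazolidin-2-one | O=C1N[C@H](Cc2ccccc2)CO1 | starting material
11 | (2E)-4-(benzyloxy)but-2-enoic pivalic anhydride | CC(C)(C)C(=O)OC(=O)/C=C/COCc1ccccc1 | intermediate
12 | (4R)-4-benzyl-3-[(2E)-4-(benzyloxy)but-2-enoyl]-1,3-oxazolidin-2-one | O=C(/C=C/COCc1ccccc1)N1[C@H](Cc2ccccc2)COC1=O | intermediate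
13 | (4R)-4-benzyl-3-{[(1R,6R)-6-[(benzyloxy)methyl]-4-[(1R)-1,3,3-trimethylcyclohexyl]cyclohex-3-en-1-yl]carbonyl}-1,3-oxazolidin-2-one | O=C([C@@H]1CC=C([C@]2(C)CCCC(C)(C)C2)C[C@H]1COCc1ccccc1)N1[C@H](Cc2ccccc2)COC1=O | intermediate
14 | {(1R,6R)-6-[(benzyloxy)methyl]-4-[(1R)-1,3,3-trimethylcyclohexyl]cyclohex-3-en-1-yl}methanol | OC[C@@H]1CC=C([C@]2(C)CCCC(C)(C)C2)C[C@H]1COCc1ccccc1 | intermediate
15 | {(1R,6R)-6-[(benzyloxy)methyl]-4-[(1R)-1,3,3-trimethylcyclohexyl]cyclohex-3-en-1-yl}methyl butanoate | CCCC(=O)OC[C@@H]1CC=C([C@]2(C)CCCC(C)(C)C2)C[C@H]1COCc1ccccc1 | intermediate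
16 | {(1R,6R)-6-[(benzyloxy)methyl]-5-hydroxy-4-[(1R)-1,3,3-trimethylcyclohexyl]cyclohex-3-en-1-yl}methyl butanoate, carbinol epimers | CCCC(=O)OC[C@@H]1CC=C([C@]2(C)CCCC(C)(C)C2)C(O)[C@H]1COCc1ccccc1 | intermediate
17 | {(1R,6R)-6-[(benzyloxy)methyl]-5-oxo-4-[(1R)-1,3,3-trimethylcyclohexyl]cyclohex-3-en-1-yl}methyl butanoate | CCCC(=O)OC[C@@H]1CC=C([C@]2(C)CCCC(C)(C)C2)C(=O)[C@H]1COCc1ccccc1 | intermediate
18 | lithium (5R,6R)-6-[(benzyloxy)methyl]-5-[(butanoyloxy)methyl]-2-[(1R)-1,3,3-trimethylcyclohexyl]cyclohex-1-en-1-olate | CCCC(=O)OC[C@@H]1CCC([C@]2(C)CCCC(C)(C)C2)=C([O-])[C@H]1COCc1ccccc1.[Li+] | intermediate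
19 | (5R,6R)-6-[(benzyloxy)methyl]-5-[(butanoyloxy)methyl]-2-[(1R)-1,3,3-trimethylcyclohexyl]cyclohex-1-en-1-yl trifluoromethanesulfonate | CCCC(=O)OC[C@@H]1CCC([C@]2(C)CCCC(C)(C)C2)=C(OS(=O)(=O)C(F)(F)F)[C@H]1COCc1ccccc1 | intermediate
20 | benzyl 3-{(5R,6S)-6-[(benzyloxy)methyl]-5-[(butanoyloxy)methyl]-2-[(1R)-1,3,3-trimethylcyclohexyl]cyclohex-1-en-1-yl}propanoate | CCCC(=O)OC[C@@H]1CCC([C@]2(C)CCCC(C)(C)C2)=C(CCC(=O)OCc2ccccc2)[C@H]1COCc1ccccc1 | intermediate
21 | 3-{(5R,6S)-5-[(butanoyloxy)methyl]-6-(hydroxymethyl)-2-[(1R)-1,3,3-trimethylcyclohexyl]cyclohex-1-en-1-yl}propanoic acid | CCCC(=O)OC[C@@H]1CCC([C@]2(C)CCCC(C)(C)C2)=C(CCC(=O)O)[C@H]1CO | intermediate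
22 | 3-{(5R,6S)-5-[(butanoyloxy)methyl]-6-formyl-2-[(1R)-1,3,3-trimethylcyclohexyl]cyclohex-1-en-1-yl}propanoic acid | CCCC(=O)OC[C@@H]1CCC([C@]2(C)CCCC(C)(C)C2)=C(CCC(=O)O)[C@H]1C=O | intermediate
23 | 1-acyl-4-(pyrrolidin-1-yl)pyridinium iodide derived from acid 22 | CCCC(=O)OC[C@@H]1CCC([C@]2(C)CCCC(C)(C)C2)=C(CCC(=O)[n+]2ccc(N3CCCC3)cc2)[C@H]1C=O.[I-] | intermediate
24 | cis-aldolate zwitterion (ring C closed; alkoxide on the O–CH carbon, acylpyridinium on the adjacent carbon) | CCCC(=O)OC[C@@H]1CCC([C@]2(C)CCCC(C)(C)C2)=C2C[C@H](C(=O)[n+]3ccc(N4CCCC4)cc3)[C@H]([O-])[C@H]21 | intermediate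
25 | CNP0144861.2: butanoate of the tricyclic β-lactone alcohol (oxetanone cis-fused to ring C; ring C fused to cyclohexene ring B; lactone α-carbon S, O–CH carbon R, ring-fusion CH S, CH–CH2O carbon R, ring-A quaternary carbon R) | CCCC(=O)OC[C@@H]1CCC([C@]2(C)CCCC(C)(C)C2)=C2C[C@@H]3C(=O)O[C@@H]3[C@H]21 | target

**Step count and risks**

Total step count: 16. Longest linear sequence: 14 (steps 1–4 and 7–16).

Step 16 is the most exposed. Under the amine base the formyl-bearing carbon may epimerise, or the tetrasubstituted double bond may slip into conjugation, before the aldol event, and the facial control at the new O–CH centre may be incomplete. The fallback is a stepwise, metal-chelated aldol followed by a separate lactonisation. It sets out from hydroxy acid 21, which is converted with thiophenol and N,N′-dicyclohexylcarbodiimide into S-phenyl 3-{(5R,6S)-5-[(butanoyloxy)methyl]-6-(hydroxymethyl)-2-[(1R)-1,3,3-trimethylcyclohexyl]cyclohex-1-en-1-yl}propanethioate F1. Dess–Martin oxidation gives the corresponding formyl thioester F2. Soft enolisation with MgBr2·OEt2 and i-Pr2NEt in CH2Cl2 should close ring C through a magnesium-bridged aldolate to the cis-β-hydroxy thioester F3. Thiophilic activation with AgOCOCF3 then closes the oxetanone, and the route is rejoined at target 25.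

Step 13 is next. Oxidative addition and transmetalation at the tetrasubstituted enol triflate next to the tert-alkyl group may be slow, so that triflate hydrolysis, reduction or β-hydride elimination of the alkylpalladium takes over. The fallback replaces the sp3 partner by an alkene. It sets out from enol triflate 19, which undergoes a Heck reaction with benzyl acrylate (Pd(OAc)2, PPh3, Et3N, DMF, 70 °C) to give benzyl (2E)-3-{(5R,6S)-6-[(benzyloxy)methyl]-5-[(butanoyloxy)methyl]-2-[(1R)-1,3,3-trimethylcyclohexyl]cyclohex-1-en-1-yl}prop-2-enoate F4. Hydrogenation over Pd/C should saturate the disubstituted conjugated double bond and remove both benzyl groups in the same operation, and the route is rejoined at hydroxy acid 21.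

Step 7 is the third. The electron-rich 2-tert-alkyl diene may oligomerise cationically under the stoichiometric aluminium Lewis acid, and chelation of the γ-benzyloxy group may erode facial control. The fallback uses iminium catalysis instead of an auxiliary. It sets out from allyl benzyl ether 7 and diene 6. Cross-metathesis of 7 with acrolein (second-generation Grubbs catalyst RuCl2(=CHPh)(PCy3)(1,3-dimesitylimidazolidin-2-ylidene), CH2Cl2, 40 °C) gives (2E)-4-(benzyloxy)but-2-enal F5. F5 adds to 6 in the presence of the enantiomer of 5-benzyl-2,2,3-trimethylimidazolidin-4-one hydrochloride that exposes the required enal face (MeNO2/H2O), giving (1R,6R)-6-[(benzyloxy)methyl]-4-[(1R)-1,3,3-trimethylcyclohexyl]cyclohex-3-ene-1-carbaldehyde F6. Reduction with NaBH4 rejoins the route at alcohol 14.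

Further compounds
F1 | step 16 | S-phenyl 3-{(5R,6S)-5-[(butanoyloxy)methyl]-6-(hydroxymethyl)-2-[(1R)-1,3,3-trimethylcyclohexyl]cyclohex-1-en-1-yl}propanethioate | CCCC(=O)OC[C@@H]1CCC([C@]2(C)CCCC(C)(C)C2)=C(CCC(=O)Sc2ccccc2)[C@H]1CO
F2 | step 16 | S-phenyl 3-{(5R,6S)-5-[(butanoyloxy)methyl]-6-formyl-2-[(1R)-1,3,3-trimethylcyclohexyl]cyclohex-1-en-1-yl}propanethioate | CCCC(=O)OC[C@@H]1CCC([C@]2(C)CCCC(C)(C)C2)=C(CCC(=O)Sc2ccccc2)[C@H]1C=O
F3 | step 16 | cis-β-hydroxy S-phenyl thioester with ring C closed (hydroxyl on the O–CH carbon, thioester on the adjacent carbon, configurations as in 25) | CCCC(=O)OC[C@@H]1CCC([C@]2(C)CCCC(C)(C)C2)=C2C[C@H](C(=O)Sc3ccccc3)[C@H](O)[C@H]21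
F4 | step 13 | benzyl (2E)-3-{(5R,6S)-6-[(benzyloxy)methyl]-5-[(butanoyloxy)methyl]-2-[(1R)-1,3,3-trimethylcyclohexyl]cyclohex-1-en-1-yl}prop-2-enoate | CCCC(=O)OC[C@@H]1CCC([C@]2(C)CCCC(C)(C)C2)=C(/C=C/C(=O)OCc2ccccc2)[C@H]1COCc1ccccc1
F5 | step 7 | (2E)-4-(benzyloxy)but-2-enal | O=C/C=C/COCc1ccccc1
F6 | step 7 | (1R,6R)-6-[(benzyloxy)methyl]-4-[(1R)-1,3,3-trimethylcyclohexyl]cyclohex-3-ene-1-carbaldehyde | O=C[C@@H]1CC=C([C@]2(C)CCCC(C)(C)C2)C[C@H]1COCc1ccccc1
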